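**Retrosynthetic overview**
- The target is read as the hydrolysed form of a 4-substituted 1,4-dihydropyridine: the two aldehydes are the ring C6 and C2 enamine carbons, the E-ethylidene is a 5-vinyl group that moves into conjugation on hydrolysis, and the α-formyl methyl ester is the C2–C3 unit of a nicotinate.
- Key disconnection at the stereocentre: an acetate silyl ketene acetal that already carries the hydroxytyrosyl ester adds to C4 of an N-benzyl nicotinate pyridinium chloride under a chiral thiourea (anion-binding organocatalysis).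
- The pyridinium salt comes from methyl 5-bromonicotinate by vinylation and N-benzylation; the ketene acetal comes from hydroxytyrosol acetate.
- No ring is built. The only ring handled is the pyridine, which is dearomatised in the key step and opened in the last step to the acyclic target.

Assumptions: hydroxytyrosol acetate is bought; the α-formyl ester stereocentre is epimerisable and is taken to settle under thermodynamic control to the drawn S epimer, while the non-labile centre is fixed by the catalyst.

**Step 1**
Reactants: 1 2-(3,4-dihydroxyphenyl)ethyl acetate (hydroxytyrosol acetate)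
Product: 2 tert-butyl[(1-{2-[3,4-bis({[tert-butyl(dimethyl)silyl]oxy})phenyl]ethoxy}ethenyl)oxy]dimethylsilane (O-silyl ketene acetal of 1 with both phenols silylated)
Conditions: TBSCl (3.5 equiv), LiN(iPr)2 (3.3 equiv, added last), DMPU, THF, −78 → 0 °C; filtered under Ar, used crude
Reagents that add atoms: tert-butyldimethylsilyl chloride, CC(C)(C)[Si](C)(C)Cl
Why: Triple deprotonation in the presence of the silyl chloride caps both phenoxides and traps the acetate enolate on oxygen (standard silyl ketene acetal formation, as used before Ireland–Claisen rearrangements); no stereocentre is formed.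

**Step 2**
Reactants: 3 methyl 5-bromopyridine-3-carboxylate; 4 potassium ethenyltrifluoroborate
Product: 5 methyl 5-ethenylpyridine-3-carboxylate
Conditions: PdCl2 (2 mol %), PPh3 (6 mol %), Cs2CO3 (3 equiv), THF–H2O 9:1, 85 °C
Reagents that add atoms: none
Why: Suzuki–Miyaura vinylation of an electron-poor 3-bromopyridine with the air-stable vinyltrifluoroborate is a standard coupling that tolerates the methyl ester; no stereocentre is formed.

**Step 3**
Reactants: 5 methyl 5-ethenylpyridine-3-carboxylate
Product: 6 1-benzyl-3-ethenyl-5-(methoxycarbonyl)pyridin-1-ium chloride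
Conditions: BnCl (1.5 equiv), BHT (trace), MeCN, 70 °C; precipitated with Et2O, dried in vacuo
Reagents that add atoms: benzyl chloride, ClCc1ccccc1
Why: Menshutkin N-alkylation gives the crystalline pyridinium chloride, which is both the activated electrophile and the chloride source for anion binding; no stereocentre is formed.

**Step 4 (key step)**
Reactants: 6 1-benzyl-3-ethenyl-5-(methoxycarbonyl)pyridin-1-ium chloride; 2 the tris-silyl ketene acetal (1.5 equiv)
Product: 7 methyl (4R)-1-benzyl-4-{2-[2-(3,4-bis{[tert-butyl(dimethyl)silyl]oxy}phenyl)ethoxy]-2-oxoethyl}-5-ethenyl-1,4-dihydropyridine-3-carboxylate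
Conditions: chiral amido-thiourea 1-[3,5-bis(trifluoromethyl)phenyl]-3-[3,3-dimethyl-1-oxo-1-(2-phenylpyrrolidin-1-yl)butan-2-yl]thiourea (10 mol %; the unlike diastereomer, used as the enantiomer that delivers 4R), MTBE, 4 Å MS, −30 → 0 °C, 48 h; short pad of Et3N-deactivated silica; 7 used at once
Reagents that add atoms: none
Why: Proposed new method: an enantioselective anion-binding Mukaiyama–Mannich-type dearomatisation in which the thiourea binds the chloride of the otherwise insoluble salt and draws the pyridinium into solution as a chiral contact ion pair with the catalyst arene stacked on one face, the soft silyl ketene acetal adds to C4 on the open face to set the (4R) centre (C4 is the site taken by ester enolates in racemic γ-additions to N-alkyl nicotinate salts), and silyl transfer to chloride releases tert-butyldimethylsilyl chloride and the catalyst; the closest known reactions are thiourea-catalysed additions of silyl ketene acetals to N-acyl isoquinolinium and pyridinium chlorides and organocatalytic C4-selective additions of enamines and indoles to N-benzyl 3-nitropyridinium salts, but an acetate ketene acetal on a 3,5-disubstituted N-alkyl nicotinate salt has not been shown.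

**Step 5**
Reactants: 7 the (4R)-dihydropyridine
Product: 10 2-(3,4-dihydroxyphenyl)ethyl (3S,4E)-4-formyl-3-[(2S)-1-methoxy-1,3-dioxopropan-2-yl]hex-4-enoate, via ring-opened enamino ester 8 (not isolated), via bis-silyl dialdehyde 9 (not isolated)
Conditions: aq. HF (48 %, 12 equiv), MeCN–H2O 10:1, 0 °C (1 h) → 20 °C (3 h); CHCl3 extraction from the acidic phase, no basic wash
Reagents that add atoms: water, O
Why: Acid-mediated enamine hydrolysis of the cyclic dienamine and vinylogous carbamate, in which protonation at the vinyl terminus gives a conjugated iminium that is hydrolysed to the E-ethylidene aldehyde (thermodynamic geometry), the N-benzyl enamino ester then hydrolyses to the α-formyl ester with loss of benzylammonium, and HF removes the two aryl silyl ethers; the catalyst-set centre is untouched and the new α-formyl ester centre is set by thermodynamic protonation (epimerisable, see assumption).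

**Compound list**
1 | 2-(3,4-dihydroxyphenyl)ethyl acetate | CC(=O)OCCc1ccc(O)c(O)c1 | starting material
2 | tert-butyl[(1-{2-[3,4-bis({[tert-butyl(dimethyl)silyl]oxy})phenyl]ethoxy}ethenyl)oxy]dimethylsilane | C=C(O[Si](C)(C)C(C)(C)C)OCCc1ccc(O[Si](C)(C)C(C)(C)C)c(O[Si](C)(C)C(C)(C)C)c1 | intermediate
3 | methyl 5-bromopyridine-3-carboxylate | COC(=O)c1cncc(Br)c1 | starting material
4 | potassium ethenyltrifluoroborate | C=C[B-](F)(F)F.[K+] | starting material
5 | methyl 5-ethenylpyridine-3-carboxylate | COC(=O)c1cncc(C=C)c1 | intermediate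
6 | 1-benzyl-3-ethenyl-5-(methoxycarbonyl)pyridin-1-ium chloride | C=Cc1cc(C(=O)OC)c[n+](Cc2ccccc2)c1.[Cl-] | intermediate
7 | methyl (4R)-1-benzyl-4-{2-[2-(3,4-bis{[tert-butyl(dimethyl)silyl]oxy}phenyl)ethoxy]-2-oxoethyl}-5-ethenyl-1,4-dihydropyridine-3-carboxylate | C=CC1=CN(Cc2ccccc2)C=C(C(=O)OC)[C@@H]1CC(=O)OCCc3ccc(O[Si](C)(C)C(C)(C)C)c(O[Si](C)(C)C(C)(C)C)c3 | intermediate
8 | 2-[3,4-bis({[tert-butyl(dimethyl)silyl]oxy})phenyl]ethyl (3R,4E)-3-[(1Z)-1-(benzylamino)-3-methoxy-3-oxoprop-1-en-2-yl]-4-formylhex-4-enoate (same spatial arrangement at C3 as in 10) | C/C=C(/C=O)[C@@H](CC(=O)OCCc1ccc(O[Si](C)(C)C(C)(C)C)c(O[Si](C)(C)C(C)(C)C)c1)/C(C(=O)OC)=C/NCc1ccccc1 | intermediate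
9 | 2-[3,4-bis({[tert-butyl(dimethyl)silyl]oxy})phenyl]ethyl (3S,4E)-4-formyl-3-[(2S)-1-methoxy-1,3-dioxopropan-2-yl]hex-4-enoate | C/C=C(/C=O)[C@@H](CC(=O)OCCc1ccc(O[Si](C)(C)C(C)(C)C)c(O[Si](C)(C)C(C)(C)C)c1)[C@@H](C=O)C(=O)OC | intermediate
10 | 2-(3,4-dihydroxyphenyl)ethyl (3S,4E)-4-formyl-3-[(2S)-1-methoxy-1,3-dioxopropan-2-yl]hex-4-enoate | C/C=C(/C=O)[C@@H](CC(=O)OCCc1ccc(O)c(O)c1)[C@@H](C=O)C(=O)OC | target

**Step count and risks**
Total step count: 5. Longest linear sequence: 4 (steps 2, 3, 4, 5).

The three steps most likely to fail are step 4, step 5 and step 1.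

Step 4 is the proposed new reaction. Its risks are attack at C2 or C6 instead of the doubly flanked C4, and weak face discrimination, since the two faces differ only through the ester and vinyl neighbours. The fallback uses known chemistry and sets out from 6 and 2. In MeCN, where the salt dissolves, the ketene acetal adds at C4 without a chiral catalyst, the classical γ-addition of ester enolate equivalents to N-alkyl nicotinate salts, and gives racemic methyl 1-benzyl-4-{2-[2-(3,4-bis{[tert-butyl(dimethyl)silyl]oxy}phenyl)ethoxy]-2-oxoethyl}-5-ethenyl-1,4-dihydropyridine-3-carboxylate F1. Preparative SFC on a chiral stationary phase then separates 7 from its (4S)-enantiomer F2, which is discarded. The fallback comes back to the route at 7.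

Step 5 may stall at a cyclic carbinolamine or at the enamino ester. The released dialdehyde may also drift to the oxa-Michael (elenolate-type) isomers, or keep some Z-ethylidene, if it is left in acid. The fallback changes the nitrogen activation so that the ring opens as an N–H enamine near neutral pH; it sets out from 5 and 2. Pyridine 5 is activated in situ with 2,2,2-trichloroethyl chloroformate under the appropriate enantiomer of the same thiourea (the established acyl-pyridinium mode of this catalyst class) to give 3-methyl 1-(2,2,2-trichloroethyl) (4R)-4-{2-[2-(3,4-bis{[tert-butyl(dimethyl)silyl]oxy}phenyl)ethoxy]-2-oxoethyl}-5-ethenylpyridine-1,3(4H)-dicarboxylate F3. Zn dust in THF with aq. NH4OAc–AcOH buffer (pH 5, 0 °C) removes the carbamate. The resulting methyl (4R)-4-{2-[2-(3,4-bis{[tert-butyl(dimethyl)silyl]oxy}phenyl)ethoxy]-2-oxoethyl}-5-ethenyl-1,4-dihydropyridine-3-carboxylate F4 hydrolyses in the same buffer with loss of ammonia. The fallback comes back to the route at 9, which is desilylated with aq. HF in MeCN as in the second half of step 5 to give 10.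

Step 1 may give C-silylation or Claisen self-condensation, and the crude high-boiling ketene acetal cannot be distilled. The fallback brings the hydroxytyrosyl group in after the key step; it sets out from 6. Bought 2,2,2-trifluoroethyl acetate is converted (LiN(iPr)2, TBSCl, THF–DMPU, −78 °C) into the distillable tert-butyl(dimethyl){[1-(2,2,2-trifluoroethoxy)ethenyl]oxy}silane F5. The step 4 conditions (thiourea enantiomer as required) with 6 give methyl (4R)-1-benzyl-5-ethenyl-4-[2-oxo-2-(2,2,2-trifluoroethoxy)ethyl]-1,4-dihydropyridine-3-carboxylate F6. Immobilised Candida antarctica lipase B with bought hydroxytyrosol (1.2 equiv, MTBE, 40 °C) transfers the activated acyl group to the primary alcohol only and gives methyl (4R)-1-benzyl-4-{2-[2-(3,4-dihydroxyphenyl)ethoxy]-2-oxoethyl}-5-ethenyl-1,4-dihydropyridine-3-carboxylate F7. Dilute aqueous acid then opens the ring as in step 5, with no silyl ether to cleave. The fallback comes back to the route at 10.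

**Further compounds**
F1 | step 4 | racemic methyl 1-benzyl-4-{2-[2-(3,4-bis{[tert-butyl(dimethyl)silyl]oxy}phenyl)ethoxy]-2-oxoethyl}-5-ethenyl-1,4-dihydropyridine-3-carboxylate | C=CC1=CN(Cc2ccccc2)C=C(C(=O)OC)C1CC(=O)OCCc3ccc(O[Si](C)(C)C(C)(C)C)c(O[Si](C)(C)C(C)(C)C)c3
F2 | step 4 | methyl (4S)-1-benzyl-4-{2-[2-(3,4-bis{[tert-butyl(dimethyl)silyl]oxy}phenyl)ethoxy]-2-oxoethyl}-5-ethenyl-1,4-dihydropyridine-3-carboxylate | C=CC1=CN(Cc2ccccc2)C=C(C(=O)OC)[C@H]1CC(=O)OCCc3ccc(O[Si](C)(C)C(C)(C)C)c(O[Si](C)(C)C(C)(C)C)c3
F3 | step 5 | 3-methyl 1-(2,2,2-trichloroethyl) (4R)-4-{2-[2-(3,4-bis{[tert-butyl(dimethyl)silyl]oxy}phenyl)ethoxy]-2-oxoethyl}-5-ethenylpyridine-1,3(4H)-dicarboxylate | C=CC1=CN(C(=O)OCC(Cl)(Cl)Cl)C=C(C(=O)OC)[C@@H]1CC(=O)OCCc3ccc(O[Si](C)(C)C(C)(C)C)c(O[Si](C)(C)C(C)(C)C)c3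
F4 | step 5 | methyl (4R)-4-{2-[2-(3,4-bis{[tert-butyl(dimethyl)silyl]oxy}phenyl)ethoxy]-2-oxoethyl}-5-ethenyl-1,4-dihydropyridine-3-carboxylate | C=CC1=CNC=C(C(=O)OC)[C@@H]1CC(=O)OCCc3ccc(O[Si](C)(C)C(C)(C)C)c(O[Si](C)(C)C(C)(C)C)c3
F5 | step 1 | tert-butyl(dimethyl){[1-(2,2,2-trifluoroethoxy)ethenyl]oxy}silane | C=C(O[Si](C)(C)C(C)(C)C)OCC(F)(F)F
F6 | step 1 | methyl (4R)-1-benzyl-5-ethenyl-4-[2-oxo-2-(2,2,2-trifluoroethoxy)ethyl]-1,4-dihydropyridine-3-carboxylate | C=CC1=CN(Cc2ccccc2)C=C(C(=O)OC)[C@@H]1CC(=O)OCC(F)(F)F
F7 | step 1 | methyl (4R)-1-benzyl-4-{2-[2-(3,4-dihydroxyphenyl)ethoxy]-2-oxoethyl}-5-ethenyl-1,4-dihydropyridine-3-carboxylate | C=CC1=CN(Cc2ccccc2)C=C(C(=O)OC)[C@@H]1CC(=O)OCCc3ccc(O)c(O)c3
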